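**Retrosynthetic overview**

1. Target 29 is (1R,2S,3R) at the indane carbons with an 8S carbinol (labels: C1 carries the 4-hydroxyphenyl group, C2 the 3,5-dihydroxyphenyl group, C3 the C8 carbinol arm; ring A is the benzo ring with hydroxyls on C5 and C7). The strategy rests on ring A: its two adjacent carbon substituents sit on C3a (meta to both oxygens) and C7a (ortho to O7, para to O5), the pattern left when a 3,5-dimethoxyaryne inserts into the acyl–CH bond of a β-ketoester.
2. C8–OH: reagent-controlled reduction of the C8 aryl ketone after the six methyl ethers are exchanged for silyl ethers; the ketone comes from the C3 ester by Weinreb amide and aryl Grignard.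
3. C1–aryl: Friedel–Crafts capture of the ring-A-stabilised C1 cation by anisole, anti to the C2 aryl group. C2 (with a temporary C1 carbinol) comes from Noyori transfer hydrogenation with dynamic kinetic resolution; C3 is set by base equilibration.
4. Five-membered ring (the only ring formed in the route; all benzene rings are bought): C2–C3 bond by oxidative coupling of the ketone and ester enolates of 15.
5. 15: aryne acyl-alkylation of β-ketoester 12 with silyl triflate 8 (bonds C3–C3a and C1–C7a); 8 from 3,5-dimethoxyphenol, 12 from 3,5-dimethoxyphenylacetic acid and Meldrum's acid.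

Key step: step 5

Remarks and assumptions: Anisole, not phenol, is taken as the arene for C1 so that no O–H is carried through the organomagnesium steps; its methyl ether is cleaved with the others. C3 is assumed not to epimerise under the transfer-hydrogenation conditions and is therefore equilibrated in a separate step. In the systematic names the carbon labelled C3 is locant 1 and the carbon labelled C1 is locant 3.

**Route**

Step 1
Reactants: 1 3,5-dimethoxyphenol
Product: 2 3,5-dimethoxyphenyl N-(propan-2-yl)carbamate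
Conditions: i-PrNCO (1.2 equiv), Et3N (0.2 equiv), CH2Cl2, rt
Reagents that add atoms: isopropyl isocyanate, CC(C)N=C=O
Why: Amine-catalysed addition of the phenol to the isocyanate (carbamoylation) installs a secondary carbamate that directs ortho-metalation and is later removed under mild base.

Step 2
Reactants: 2 3,5-dimethoxyphenyl N-(propan-2-yl)carbamate
Product: 6 3,5-dimethoxy-2-(trimethylsilyl)phenyl N-(propan-2-yl)carbamate, via N-silyl carbamate 3 (not isolated), via aryllithium 4 (not isolated), via doubly silylated carbamate 5 (not isolated)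
Conditions: TBSOTf (1.1 equiv), TMEDA (1.1 equiv), Et2O, 0 °C → rt; TMEDA (2 equiv), n-BuLi (2 equiv), −78 °C; Me3SiCl (3.5 equiv), −78 °C → rt; aq. NaHSO4
Reagents that add atoms: chlorotrimethylsilane, C[Si](C)(C)Cl
Why: Snieckus–Hoppe directed ortho-metalation: in situ N-silylation masks the N–H, the carbamate and the neighbouring methoxy group together direct lithiation to the carbon between them (the two such carbons are equivalent by symmetry and are preferred over the carbon between the two methoxy groups because the carbamate is the stronger director), the aryllithium is C-silylated and the N-silyl group is lost in the acidic work-up.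

Step 3
Reactants: 6 3,5-dimethoxy-2-(trimethylsilyl)phenyl N-(propan-2-yl)carbamate
Product: 8 3,5-dimethoxy-2-(trimethylsilyl)phenyl trifluoromethanesulfonate, via silylphenol 7 (not isolated)
Conditions: DBU (1.5 equiv), Et2NH (1.2 equiv), MeCN, 40 °C; then PhNTf2 (1.5 equiv), rt
Reagents that add atoms: N-phenylbis(trifluoromethanesulfonimide), O=S(=O)(N(c1ccccc1)S(=O)(=O)C(F)(F)F)C(F)(F)F
Why: E1cB cleavage of the secondary carbamate (the isocyanate is trapped by diethylamine) frees the hindered phenoxide, which is triflated in the same flask, the standard one-pot route to ortho-silylaryl triflates.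

Step 4
Reactants: 9 2-(3,5-dimethoxyphenyl)acetic acid; 10 Meldrum's acid
Product: 12 methyl 4-(3,5-dimethoxyphenyl)-3-oxobutanoate, via acyl Meldrum's acid 11 (not isolated)
Conditions: DCC (1.1 equiv), DMAP (1.1 equiv), CH2Cl2, 0 °C → rt; filtration, aq. KHSO4 wash; then MeOH, reflux
Reagents that add atoms: methanol, CO
Why: C-acylation of Meldrum's acid by the carbodiimide-activated acid, then thermal methanolysis with loss of acetone and carbon dioxide (Oikawa–Yonemitsu β-ketoester synthesis).

Step 5
Reactants: 8 3,5-dimethoxy-2-(trimethylsilyl)phenyl trifluoromethanesulfonate (1.25 equiv); 12 methyl 4-(3,5-dimethoxyphenyl)-3-oxobutanoate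
Product: 15 methyl 2-{2-[2-(3,5-dimethoxyphenyl)acetyl]-3,5-dimethoxyphenyl}acetate, via aryne 13 (not isolated), via benzocyclobutenoxide 14 (not isolated)
Conditions: CsF (2.5 equiv), MeCN (0.2 M), 80 °C
Reagents that add atoms: none
Why: Fluoride attacks silicon of 8 and expels triflate to give aryne 13; the cesium enolate of 12 adds through its central carbon to the aryne carbon remote from the flanking methoxy group (the future C3a), because the inductively withdrawing C–O bond and the distortion of the aryne place the developing aryl anion on the carbon next to oxygen (the future C7a). That aryl anion adds to the ketone carbonyl to give benzocyclobutenoxide 14 (a transient four-membered ring closed by 4-exo-trig addition), which fragments by retro-aldol-type C–C cleavage to the ester-stabilised benzylic anion and is protonated, so the acyl group (C1, C2) ends on C7a and the CH2CO2Me arm (C3, C8) on C3a. This is the aryne acyl-alkylation, the formal insertion of an aryne into the C–C bond of a β-ketoester, known for 3-alkoxy and 3,5-dialkoxy arynes and for ketoesters derived from arylacetic acids. No ring of the product is closed and no stereocentre is formed. The only selectivity required is regiochemical and is secured by the methoxy group next to the aryne bond. The ketoester is kept limiting so that the less acidic product is not arylated further.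

Step 6
Reactants: 15 methyl 2-{2-[2-(3,5-dimethoxyphenyl)acetyl]-3,5-dimethoxyphenyl}acetate
Product: 17 methyl (1R*,2S*)-2-(3,5-dimethoxyphenyl)-4,6-dimethoxy-3-oxo-2,3-dihydro-1H-indene-1-carboxylate (racemic trans), via dilithium bis-enolate 16 (not isolated)
Conditions: LiN(i-Pr)2 (2.2 equiv), THF, −78 °C (15 added slowly to the base); Fe(acac)3 (2.2 equiv), THF, −78 °C → rt; aq. NH4Cl
Reagents that add atoms: none
Why: Intramolecular oxidative enolate heterocoupling: trivalent iron oxidises the aryl-conjugated ketone enolate to the C2 radical, which adds 5-exo-trig to the ester enolate carbon C3 and the resulting radical anion gives up a second electron, closing the five-membered ring through C2–C3; both stereocentres form racemic and the acidic C2–H lets the product settle as the trans isomer.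

Step 7
Reactants: 17 methyl (1R*,2S*)-2-(3,5-dimethoxyphenyl)-4,6-dimethoxy-3-oxo-2,3-dihydro-1H-indene-1-carboxylate
Product: 18 methyl (2S,3R)-2-(3,5-dimethoxyphenyl)-3-hydroxy-4,6-dimethoxy-2,3-dihydro-1H-indene-1-carboxylate as a mixture of epimers at the ester-bearing carbon (label C3)
Conditions: RuCl[(R,R)-TsDPEN](p-cymene) (2 mol %), HCO2H (5 equiv), Et3N (10 equiv), DMF, 40 °C, degassed
Reagents that add atoms: none
Why: Noyori asymmetric transfer hydrogenation with dynamic kinetic resolution: C2 racemises through the enol in the amine-rich medium while the (R,R) catalyst delivers hydride to one carbonyl face and anti to the C2 aryl group, which should set the carbinol carbon (label C1) as R and C2 as S with hydroxyl and aryl cis; C3 is not controlled here, and the amine-rich medium spares the acid-sensitive dimethoxybenzylic alcohol.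

Step 8
Reactants: 18 methyl (2S,3R)-2-(3,5-dimethoxyphenyl)-3-hydroxy-4,6-dimethoxy-2,3-dihydro-1H-indene-1-carboxylate (epimer mixture)
Product: 19 methyl (1R,2S,3R)-2-(3,5-dimethoxyphenyl)-3-hydroxy-4,6-dimethoxy-2,3-dihydro-1H-indene-1-carboxylate
Conditions: NaOMe (0.5 equiv), MeOH, 40 °C
Reagents that add atoms: none
Why: Thermodynamic epimerisation through the ester enolate: C3 is the only acidic stereocentre left and should settle trans to the C2 aryl group (3R in the labels, locant 1R), any lactone formed from the all-cis epimer being reopened by methoxide.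

Step 9
Reactants: 19 methyl (1R,2S,3R)-2-(3,5-dimethoxyphenyl)-3-hydroxy-4,6-dimethoxy-2,3-dihydro-1H-indene-1-carboxylate; 20 anisole
Product: 21 methyl (1R,2S,3R)-2-(3,5-dimethoxyphenyl)-4,6-dimethoxy-3-(4-methoxyphenyl)-2,3-dihydro-1H-indene-1-carboxylate
Conditions: TfOH (10 mol %), anisole/CH2Cl2 (1:1), 0.01 M in 19, −40 °C → 0 °C
Reagents that add atoms: none
Why: Friedel–Crafts benzylation by an SN1 path: the C1 cation is stabilised by the ortho (C7) and para (C5) methoxy groups of ring A and is captured by the para carbon of anisole on the face anti to the C2 aryl group, which sets C1 as R (1,2-trans); C3 is inert to acid, so material that passes through the indene and is re-protonated from the other face emerges as a separable 2,3-cis diastereomer and not as the enantiomer.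

Step 10
Reactants: 21 methyl (1R,2S,3R)-2-(3,5-dimethoxyphenyl)-4,6-dimethoxy-3-(4-methoxyphenyl)-2,3-dihydro-1H-indene-1-carboxylate
Product: 22 (1R,2S,3R)-2-(3,5-dimethoxyphenyl)-N,4,6-trimethoxy-3-(4-methoxyphenyl)-N-methyl-2,3-dihydro-1H-indene-1-carboxamide
Conditions: MeNHOMe·HCl (3 equiv), i-PrMgCl (6 equiv), THF, −20 °C → 0 °C
Reagents that add atoms: N,O-dimethylhydroxylamine hydrochloride, CNOC.Cl
Why: Aminolysis of the ester by the chloromagnesium amide of N,O-dimethylhydroxylamine gives the Weinreb amide; C3 already has the thermodynamic trans configuration, so transient enolisation does no harm.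

Step 11
Reactants: 22 (1R,2S,3R)-2-(3,5-dimethoxyphenyl)-N,4,6-trimethoxy-3-(4-methoxyphenyl)-N-methyl-2,3-dihydro-1H-indene-1-carboxamide; 23 (4-methoxyphenyl)magnesium bromide
Product: 25 [(1R,2S,3R)-2-(3,5-dimethoxyphenyl)-4,6-dimethoxy-3-(4-methoxyphenyl)-2,3-dihydro-1H-inden-1-yl](4-methoxyphenyl)methanone, via magnesium hemiaminal 24 (not isolated)
Conditions: 23 (3 equiv), THF, 0 °C → rt; aq. NH4Cl
Reagents that add atoms: none
Why: Weinreb ketone synthesis: the N-methoxy chelate holds the tetrahedral adduct until work-up, so only one aryl group is added and the C8 ketone results.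

Step 12
Reactants: 25 [(1R,2S,3R)-2-(3,5-dimethoxyphenyl)-4,6-dimethoxy-3-(4-methoxyphenyl)-2,3-dihydro-1H-inden-1-yl](4-methoxyphenyl)methanone
Product: 26 [(1R,2S,3R)-2-(3,5-dihydroxyphenyl)-4,6-dihydroxy-3-(4-hydroxyphenyl)-2,3-dihydro-1H-inden-1-yl](4-hydroxyphenyl)methanone
Conditions: BBr3 (15 equiv), CH2Cl2, −78 °C → rt; MeOH then H2O, 0 °C
Reagents that add atoms: none
Why: Lewis-acid cleavage of all six aryl methyl ethers at the ketone stage, since a C8 carbinol would ionise under BBr3; the trans disposition of the C2 aryl group and the C3 acyl group rules out cyclisation of the activated carbonyl onto that ring.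

Step 13
Reactants: 26 [(1R,2S,3R)-2-(3,5-dihydroxyphenyl)-4,6-dihydroxy-3-(4-hydroxyphenyl)-2,3-dihydro-1H-inden-1-yl](4-hydroxyphenyl)methanone
Product: 27 hexakis(tert-butyldimethylsilyl) ether of 26
Conditions: TBSCl (9 equiv), imidazole (18 equiv), DMF, rt → 40 °C
Reagents that add atoms: tert-butyldimethylsilyl chloride, CC(C)(C)[Si](C)(C)Cl
Why: Silylation of the six phenols gives a neutral, organic-soluble ketone that is compatible with borane.

Step 14
Reactants: 27 hexakis(tert-butyldimethylsilyl) ether of 26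
Product: 28 (S)-carbinol at C8 of the hexakis(tert-butyldimethylsilyl) ether, (1R,2S,3R) at the indane carbons
Conditions: 2-methyl-CBS-oxazaborolidine (0.5 equiv, whichever antipode gives the 8S carbinol), BH3·SMe2 (1.5 equiv), THF, −20 °C; MeOH, then aq. NH4Cl
Reagents that add atoms: none
Why: Corey–Bakshi–Shibata reduction under reagent control: with the aryl group as the large substituent, the chosen enantiomer of the oxazaborolidine should deliver hydride to the face that gives the 8S carbinol.

Step 15
Reactants: 28 (S)-carbinol hexakis(tert-butyldimethylsilyl) ether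
Product: 29 (1R,2S,3R)-2-(3,5-dihydroxyphenyl)-1-[(S)-hydroxy(4-hydroxyphenyl)methyl]-3-(4-hydroxyphenyl)-2,3-dihydro-1H-indene-4,6-diol
Conditions: Bu4NF (8 equiv), AcOH (8 equiv), THF, 0 °C
Reagents that add atoms: none
Why: Fluoride cleaves the six aryl silyl ethers, and the acetic acid buffer keeps the phenols protonated so that the 4-hydroxybenzylic alcohol should neither ionise nor eliminate; no stereocentre is touched.

**Compound list**

1 | 3,5-dimethoxyphenol | COc1cc(O)cc(OC)c1 | starting material
2 | 3,5-dimethoxyphenyl N-(propan-2-yl)carbamate | COc1cc(OC)cc(OC(=O)NC(C)C)c1 | intermediate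
3 | 3,5-dimethoxyphenyl N-(tert-butyldimethylsilyl)-N-(propan-2-yl)carbamate | COc1cc(OC)cc(OC(=O)N(C(C)C)[Si](C)(C)C(C)(C)C)c1 | intermediate (not isolated)
4 | [2-({[tert-butyl(dimethyl)silyl](propan-2-yl)carbamoyl}oxy)-4,6-dimethoxyphenyl]lithium | COc1cc(OC)c([Li])c(OC(=O)N(C(C)C)[Si](C)(C)C(C)(C)C)c1 | intermediate (not isolated)
5 | 3,5-dimethoxy-2-(trimethylsilyl)phenyl N-(tert-butyldimethylsilyl)-N-(propan-2-yl)carbamate | COc1cc(OC)c([Si](C)(C)C)c(OC(=O)N(C(C)C)[Si](C)(C)C(C)(C)C)c1 | intermediate (not isolated)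
6 | 3,5-dimethoxy-2-(trimethylsilyl)phenyl N-(propan-2-yl)carbamate | COc1cc(OC)c([Si](C)(C)C)c(OC(=O)NC(C)C)c1 | intermediate
7 | 3,5-dimethoxy-2-(trimethylsilyl)phenol | COc1cc(O)c([Si](C)(C)C)c(OC)c1 | intermediate (not isolated)
8 | 3,5-dimethoxy-2-(trimethylsilyl)phenyl trifluoromethanesulfonate | COc1cc(OC)c([Si](C)(C)C)c(OS(=O)(=O)C(F)(F)F)c1 | intermediate
9 | 2-(3,5-dimethoxyphenyl)acetic acid | COc1cc(CC(=O)O)cc(OC)c1 | starting material
10 | Meldrum's acid (2,2-dimethyl-1,3-dioxane-4,6-dione) | CC1(C)OC(=O)CC(=O)O1 | starting material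
11 | 5-[2-(3,5-dimethoxyphenyl)-1-hydroxyethylidene]-2,2-dimethyl-1,3-dioxane-4,6-dione | COc1cc(CC(O)=C2C(=O)OC(C)(C)OC2=O)cc(OC)c1 | intermediate (not isolated)
12 | methyl 4-(3,5-dimethoxyphenyl)-3-oxobutanoate | COC(=O)CC(=O)Cc1cc(OC)cc(OC)c1 | intermediate
13 | 3,5-dimethoxybenzyne (1,2-didehydro-3,5-dimethoxybenzene) | COC1=CC(OC)=CC#C1 | intermediate (not isolated)
14 | cesium salt of methyl 7-[(3,5-dimethoxyphenyl)methyl]-7-hydroxy-3,5-dimethoxybicyclo[4.2.0]octa-1,3,5-triene-8-carboxylate (benzocyclobutenoxide, stereocentres not defined) | [Cs+].COC(=O)C1c2cc(OC)cc(OC)c2C1([O-])Cc1cc(OC)cc(OC)c1 | intermediate (not isolated)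
15 | methyl 2-{2-[2-(3,5-dimethoxyphenyl)acetyl]-3,5-dimethoxyphenyl}acetate | COC(=O)Cc1cc(OC)cc(OC)c1C(=O)Cc1cc(OC)cc(OC)c1 | intermediate
16 | dilithium bis-enolate of 15 (ketone enolate and ester enolate) | [Li+].[Li+].COC([O-])=Cc1cc(OC)cc(OC)c1C([O-])=Cc1cc(OC)cc(OC)c1 | intermediate (not isolated)
17 | methyl (1R*,2S*)-2-(3,5-dimethoxyphenyl)-4,6-dimethoxy-3-oxo-2,3-dihydro-1H-indene-1-carboxylate (racemic, trans; one enantiomer drawn) | O=C1c2c(OC)cc(OC)cc2[C@H](C(=O)OC)[C@H]1c1cc(OC)cc(OC)c1 | intermediate
18 | methyl (2S,3R)-2-(3,5-dimethoxyphenyl)-3-hydroxy-4,6-dimethoxy-2,3-dihydro-1H-indene-1-carboxylate (both epimers at locant 1; hydroxyl and aryl cis) | O[C@H]1c2c(OC)cc(OC)cc2C(C(=O)OC)[C@H]1c1cc(OC)cc(OC)c1 | intermediate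
19 | methyl (1R,2S,3R)-2-(3,5-dimethoxyphenyl)-3-hydroxy-4,6-dimethoxy-2,3-dihydro-1H-indene-1-carboxylate | O[C@H]1c2c(OC)cc(OC)cc2[C@H](C(=O)OC)[C@H]1c1cc(OC)cc(OC)c1 | intermediate
20 | anisole | COc1ccccc1 | starting material
21 | methyl (1R,2S,3R)-2-(3,5-dimethoxyphenyl)-4,6-dimethoxy-3-(4-methoxyphenyl)-2,3-dihydro-1H-indene-1-carboxylate | COc1ccc([C@@H]2c3c(OC)cc(OC)cc3[C@H](C(=O)OC)[C@H]2c2cc(OC)cc(OC)c2)cc1 | intermediate
22 | (1R,2S,3R)-2-(3,5-dimethoxyphenyl)-N,4,6-trimethoxy-3-(4-methoxyphenyl)-N-methyl-2,3-dihydro-1H-indene-1-carboxamide | COc1ccc([C@@H]2c3c(OC)cc(OC)cc3[C@H](C(=O)N(C)OC)[C@H]2c2cc(OC)cc(OC)c2)cc1 | intermediate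
23 | (4-methoxyphenyl)magnesium bromide | COc1ccc([Mg]Br)cc1 | starting material
24 | bromomagnesium salt of the N-methoxy-N-methyl hemiaminal formed from 22 and 23 (tetrahedral at C8, configuration there not defined) | COc1ccc([C@@H]2c3c(OC)cc(OC)cc3[C@H](C(O[Mg]Br)(N(C)OC)c3ccc(OC)cc3)[C@H]2c2cc(OC)cc(OC)c2)cc1 | intermediate (not isolated)
25 | [(1R,2S,3R)-2-(3,5-dimethoxyphenyl)-4,6-dimethoxy-3-(4-methoxyphenyl)-2,3-dihydro-1H-inden-1-yl](4-methoxyphenyl)methanone | COc1ccc([C@@H]2c3c(OC)cc(OC)cc3[C@H](C(=O)c3ccc(OC)cc3)[C@H]2c2cc(OC)cc(OC)c2)cc1 | intermediate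
26 | [(1R,2S,3R)-2-(3,5-dihydroxyphenyl)-4,6-dihydroxy-3-(4-hydroxyphenyl)-2,3-dihydro-1H-inden-1-yl](4-hydroxyphenyl)methanone | Oc1ccc([C@@H]2c3c(O)cc(O)cc3[C@H](C(=O)c3ccc(O)cc3)[C@H]2c2cc(O)cc(O)c2)cc1 | intermediate
27 | hexakis(tert-butyldimethylsilyl) ether of 26 | CC(C)(C)[Si](C)(C)Oc1ccc([C@@H]2c3c(O[Si](C)(C)C(C)(C)C)cc(O[Si](C)(C)C(C)(C)C)cc3[C@H](C(=O)c3ccc(O[Si](C)(C)C(C)(C)C)cc3)[C@H]2c2cc(O[Si](C)(C)C(C)(C)C)cc(O[Si](C)(C)C(C)(C)C)c2)cc1 | intermediate
28 | (S)-[(1R,2S,3R)-indan-1-yl](aryl)methanol derived from 27, all six phenols as tert-butyldimethylsilyl ethers | CC(C)(C)[Si](C)(C)Oc1ccc([C@@H]2c3c(O[Si](C)(C)C(C)(C)C)cc(O[Si](C)(C)C(C)(C)C)cc3[C@H]([C@H](O)c3ccc(O[Si](C)(C)C(C)(C)C)cc3)[C@H]2c2cc(O[Si](C)(C)C(C)(C)C)cc(O[Si](C)(C)C(C)(C)C)c2)cc1 | intermediate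
29 | (1R,2S,3R)-2-(3,5-dihydroxyphenyl)-1-[(S)-hydroxy(4-hydroxyphenyl)methyl]-3-(4-hydroxyphenyl)-2,3-dihydro-1H-indene-4,6-diol | Oc1ccc([C@@H]2c3c(O)cc(O)cc3[C@H]([C@H](O)c3ccc(O)cc3)[C@H]2c2cc(O)cc(O)c2)cc1 | target

**Step count and risks**

Total step count: 15. Longest linear sequence: 14 steps (steps 1–3, then 5–15, from 3,5-dimethoxyphenol).

The three steps most likely to fail:

Step 6 (oxidative ring closure). Before the second deprotonation the ketone enolate may attack the methyl ester (intramolecular Claisen condensation to a six-membered diketone), and the radical may couple between molecules or the acidic product may be oxidised further. The fallback sets out from 15 and returns at 17 by a polar ring closure. SeO2 in aqueous dioxane at 90 °C should oxidise the doubly activated ketone methylene to the 1,2-diketone methyl 2-{2-[2-(3,5-dimethoxyphenyl)-2-oxoacetyl]-3,5-dimethoxyphenyl}acetate F1. DBU in MeCN should then close the five-membered ring by intramolecular Knoevenagel condensation of the arylacetate carbon C3 onto the C2 carbonyl (5-exo-trig aldol, then dehydration) to give the indenone methyl 2-(3,5-dimethoxyphenyl)-4,6-dimethoxy-3-oxo-3H-indene-1-carboxylate F2. Zn in AcOH should reduce the doubly activated C2=C3 bond, and the product equilibrates to the trans indanone 17. In this path no enolisable ketone is present while the ester is deprotonated, so the Claisen closure cannot occur.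

Step 9 (arylation at C1). The cation may lose the C2 proton (indene formation, with loss of the C2 configuration in the part that is re-protonated), and it may be captured by a dimethoxyaryl ring of a second molecule, because anisole is a much weaker nucleophile than those rings. The fallback sets out from 19 and returns at 21; it replaces the arene by a far more nucleophilic dienol ether and aromatises afterwards. 19 with 1-methoxycyclohexa-1,3-diene (3 equiv) and Bi(OTf)3 (5 mol %) in CH2Cl2 at −40 °C should be alkylated at the terminal carbon of the dienol ether, anti to the C2 aryl group. Aqueous work-up hydrolyses the oxocarbenium ion to methyl (1R,2S,3S)-2-(3,5-dimethoxyphenyl)-4,6-dimethoxy-3-(4-oxocyclohex-2-en-1-yl)-2,3-dihydro-1H-indene-1-carboxylate F3 (mixture at the cyclohexenyl carbon, which is lost next). Aerobic dehydrogenation with Pd(O2CCF3)2, 2-(dimethylamino)pyridine and TsOH under O2 in DMSO at 80 °C (divalent palladium) should give the phenol methyl (1R,2S,3R)-2-(3,5-dimethoxyphenyl)-3-(4-hydroxyphenyl)-4,6-dimethoxy-2,3-dihydro-1H-indene-1-carboxylate F4. MeI and K2CO3 in acetone then give 21.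

Step 14 (C8 reduction). The C3 stereocentre may oppose the catalyst and lower the facial selectivity, or the crowded silylated ketone may react too slowly. The fallback sets out from 21 and returns at 28; it reverses the order of bond formation at C8, so that an aryl nucleophile adds to an aldehyde. BBr3 in CH2Cl2 with a methanol quench (which re-esterifies any acid) should give methyl (1R,2S,3R)-2-(3,5-dihydroxyphenyl)-4,6-dihydroxy-3-(4-hydroxyphenyl)-2,3-dihydro-1H-indene-1-carboxylate F5. TBSCl and imidazole in DMF give its pentakis(tert-butyldimethylsilyl) ether F6, and i-Bu2AlH in CH2Cl2 at −78 °C gives the corresponding (1R,2S,3R)-indene-1-carbaldehyde pentakis(tert-butyldimethylsilyl) ether F7. {4-[(tert-Butyldimethylsilyl)oxy]phenyl}magnesium bromide F8, made from commercial (4-bromophenoxy)(tert-butyl)dimethylsilane and Mg in THF, is added at −78 °C. Felkin–Anh addition anti to the C3–C3a bond is expected to favour the 8S carbinol 28, because the intrinsic sense of aryl addition to the aldehyde is opposite to that of hydride addition to ketone 27.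

**Further compounds**

F1 | step 6 | methyl 2-{2-[2-(3,5-dimethoxyphenyl)-2-oxoacetyl]-3,5-dimethoxyphenyl}acetate | COC(=O)Cc1cc(OC)cc(OC)c1C(=O)C(=O)c1cc(OC)cc(OC)c1
F2 | step 6 | methyl 2-(3,5-dimethoxyphenyl)-4,6-dimethoxy-3-oxo-3H-indene-1-carboxylate | COC(=O)C1=C(c2cc(OC)cc(OC)c2)C(=O)c2c(OC)cc(OC)cc12
F3 | step 9 | methyl (1R,2S,3S)-2-(3,5-dimethoxyphenyl)-4,6-dimethoxy-3-(4-oxocyclohex-2-en-1-yl)-2,3-dihydro-1H-indene-1-carboxylate (cyclohexenyl carbon not defined) | O=C1C=CC(CC1)[C@@H]2c3c(OC)cc(OC)cc3[C@H](C(=O)OC)[C@H]2c2cc(OC)cc(OC)c2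
F4 | step 9 | methyl (1R,2S,3R)-2-(3,5-dimethoxyphenyl)-3-(4-hydroxyphenyl)-4,6-dimethoxy-2,3-dihydro-1H-indene-1-carboxylate | Oc1ccc(cc1)[C@@H]2c3c(OC)cc(OC)cc3[C@H](C(=O)OC)[C@H]2c2cc(OC)cc(OC)c2
F5 | step 14 | methyl (1R,2S,3R)-2-(3,5-dihydroxyphenyl)-4,6-dihydroxy-3-(4-hydroxyphenyl)-2,3-dihydro-1H-indene-1-carboxylate | Oc1ccc([C@@H]2c3c(O)cc(O)cc3[C@H](C(=O)OC)[C@H]2c2cc(O)cc(O)c2)cc1
F6 | step 14 | pentakis(tert-butyldimethylsilyl) ether of F5 | CC(C)(C)[Si](C)(C)Oc1ccc([C@@H]2c3c(O[Si](C)(C)C(C)(C)C)cc(O[Si](C)(C)C(C)(C)C)cc3[C@H](C(=O)OC)[C@H]2c2cc(O[Si](C)(C)C(C)(C)C)cc(O[Si](C)(C)C(C)(C)C)c2)cc1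
F7 | step 14 | (1R,2S,3R)-2-[3,5-bis(tert-butyldimethylsilyloxy)phenyl]-4,6-bis(tert-butyldimethylsilyloxy)-3-[4-(tert-butyldimethylsilyloxy)phenyl]-2,3-dihydro-1H-indene-1-carbaldehyde | CC(C)(C)[Si](C)(C)Oc1ccc([C@@H]2c3c(O[Si](C)(C)C(C)(C)C)cc(O[Si](C)(C)C(C)(C)C)cc3[C@H](C=O)[C@H]2c2cc(O[Si](C)(C)C(C)(C)C)cc(O[Si](C)(C)C(C)(C)C)c2)cc1
F8 | step 14 | {4-[(tert-butyldimethylsilyl)oxy]phenyl}magnesium bromide | CC(C)(C)[Si](C)(C)Oc1ccc([Mg]Br)cc1
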